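## The problem

The target 25 is a flavonol: a 4H-chromen-4-one (rings A and C fused) that carries ring B on C2 through the single C2–C1' bond. It has no stereocenter, so the difficulty lies in regiochemistry and in telling six oxygens apart. O3, O5 and O2' end as free hydroxyls and O7, O8 and O4' as methyl ethers, which rules out a global demethylation at the end. In ring A the acyl carbon C4a must be placed between O1 and O5, two oxygens that must themselves be differentiated, while C6 is activated just as strongly and must stay unsubstituted. In ring B the 2'-OH and the 4'-OMe sit on a resorcinol pattern and should be distinguished without a selective monoprotection. The finished flavonol (enolic 3-OH next to the C4 carbonyl, chelated 5-OH, electron-rich rings) is sensitive to base, air and strong Lewis acids, and the pyranone is opened by hard nucleophiles at C2, so the closing steps must be neutral and mild. The feature that opens the key step is that ring B is attached through C1', ortho to the oxygen on C2' and para to that on C4'. C2'–C3'–C4'–C5' therefore map onto a 1,1,3-trioxygenated butadiene and C1'–C6' onto a triple bond held at C2, which the C4 carbonyl polarizes through C2=C3.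

## Retrosynthesis

**25 from 24.** The last disconnection cuts the two O–CH2Ph bonds at O3 and O5 of 24. Benzyl is preferred to methyl, silyl or acyl at these positions because it leaves under neutral hydrogenolysis, which touches neither the three methyl ethers nor the pyranone. O2' needs no protecting group because it emerges free from the construction of ring B. The forward step only has to stop before C2=C3 is reduced.

**24 from 18 and 21.** Ring B of 24 is cut at C1'–C2' and C5'–C6'. The neighbouring cut, C2–C1', would require a cross-coupling with a ring B metal reagent in which O2' is protected differently from O4'. The chosen cut stores that difference in diene 21: a silyl ketene acetal carbon becomes C2' and an enol ether carbon becomes C4'. Ring B shrinks to the two carbons of the ethynyl group in 18, which already carries the full oxygenation of rings A and C. The forward reaction must bond the CH2 terminus of 21 to the terminal alkyne carbon, must react at the triple bond only, and must aromatize by loss of methanol and not of the silyloxy group.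

**21 from 19.** Diene 21 is cut at O–Si back to the β-methoxy enoate 19. γ-Deprotonation and O-silylation is the standard entry to such vinylketene acetals, and a four-carbon ester with the methoxy group already in place is the simplest possible source.

**18 from 17, 15, 16 and 13.** The terminal alkyne of 18 is cut at C(sp)–Si to the silyl alkyne 17, and 17 at C2–C(sp) to iodide 15 and alkyne 16. Iodide 15 is in turn cut at C2–I to the C2–H chromone 13. Building the alkyne into a ring-closing condensation was weighed against this, but it would expose an ynone to enolate chemistry. C2–H of a 3-alkoxychromone is the one acidic ring position once C3 is blocked, so the metalation is site-defined. The forward steps ask for a base that deprotonates C2 without adding to it and for coupling conditions free of nucleophilic amines.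

**13 from 10.** Ring C of 13 is cut at O1–C2 and C2–C3. C2 is a one-carbon unit at the formic acid oxidation level attached to the α-carbon of ketone 10, and O1 is the phenol masked as a MOM acetal. Condensations that bring in ring B at this stage (aroyl transfer followed by cyclodehydration) are the neighbours of this cut; they are set aside because C2 has to stay unsubstituted for the alkyne. O3 arrives with the benzyloxyacetyl unit, so no oxidation at C3 is needed. Unmasking the phenol must trigger ring closure.

**10 from 5 and 7; 7 from 6.** Ketone 10 is cut at C4–C4a to the arene 5 and the Weinreb amide 7, itself one step from acid chloride 6. A Friedel–Crafts acylation would not discriminate between the two activated ring positions and its Lewis acid would strip the benzyl ethers. Directed ortho-metalation puts lithium on the one carbon flanked by the MOM acetal and the benzyloxy group. The forward step asks the MOM acetal to outrank the methoxy group that flanks the other doubly activated C–H.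

**5 from 4, 2 and 1.** Arene 5 is cut at O–benzyl to phenol 4, and 4 at C(aryl)–O to aldehyde 2 through an aryl formate. Aldehyde 2 is cut at O–MOM to the commercial aldehyde 1. In 1 the future O1 is already a free phenol and the future O5 is marked by the formyl carbon, so the two oxygens that flank C4a are differentiated from the first step and no selective protection of a resorcinol is needed.

## Roads not taken

**Alternative 1:** The cut is C2–C1', made intramolecularly. A 3-O–CH2–O-aryl acetal A2 ties a 2-bromo-5-methoxyphenyl group to O3 of the 5-O-benzyl chromone. Under Pd(OAc)2 with PCy3·HBF4, K2CO3 and pivalic acid, zerovalent palladium inserts into the C1'–Br bond and C2–H is broken by concerted metalation–deprotonation. Reductive elimination gives the bridged flavonol A1, in which a seven-membered 1,3-dioxepine temporarily links rings C and B.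
- Merits: the tether fixes both the site (C2) and the ortho relation between the new bond and O2'. Ring B comes from a simple bromophenol with OH and OMe already distinguished. No C2 halogenation, alkyne or diene is needed, and the route would probably be three or four steps shorter and more convergent than the chosen one.
- Weak points: A2 is a mixed formaldehyde acetal of an enolic 3-hydroxyl and a phenol, both good leaving groups; it must be made through a chloromethyl aryl ether and must survive carbonate and pivalate at high temperature. The C–H cleavage passes through an eight-membered palladacycle, so protodebromination can compete. O3 must be free while O5 is benzylated before tethering, which adds a differentiation inside the chromone. A1 needs an acidic acetal cleavage in addition to hydrogenolysis.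
- Comparison: on step count and convergence this road is better. The chosen plan sets against it that it needs no tether and no distinction between O3 and O5, and that its critical step runs under neutral thermal conditions. Neither key step has been shown on this ring system.

**Alternative 2:** The cut is O1–C8a and C4–C4a. Fluoride (CsF) converts the silyl bis(triflate) A4 into the C8a–C4a aryne that keeps a triflate on C5. The ketone enolate oxygen of the ring B β-keto ester A5 adds at C8a, and the C4a aryl anion attacks the ester to close ring C, giving the 5-triflyloxy flavonol ether A3.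
- Merits: ring C is closed in one step from two fragments of similar size, O3 and ring B arrive together in A5, O5 is automatically different from the methyl ethers, and no C2 metalation is needed.
- Weak points: the aryne from A4 is flanked by the C8 methoxy group on one side and the C5 triflate on the other, and these direct the nucleophile to opposite aryne carbons. The triflate should dominate but the methoxy group erodes the preference. β-Keto ester enolates usually attack arynes through carbon and then insert the aryne into the C–C bond, which would give a different skeleton. A4 is a pentasubstituted benzene needing its own multistep synthesis with the same ring A regiochemistry problem. A3 requires S–O cleavage of the triflate before hydrogenolysis.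
- Comparison: if both selectivities held, the longest linear sequence would be shorter than in the chosen plan. The chosen plan sets against this a key step with a single, electronically matched orientation issue, and ring A chemistry that Alternative 2 would need in similar form for A4 anyway.

**Alternative 3:** The cut is C4a–C4, C4–C3 and O1–C2. The iodophenol A7, carbon monoxide and the arylacetylene A8 combine under PdCl2(PPh3)2 in diethylamine. Oxidative addition, CO insertion and acyl–alkynyl coupling give an ynone, which the amine closes 6-endo to the flavone A6.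
- Merits: three bonds and ring C form in one operation from simple components. A7 would come from arene 5 by the same directed lithiation (iodine quench, MOM removal). Of the four strategies this ring construction has the best precedent for flavones, and the route would be shorter than the chosen one.
- Weak points: A6 has no oxygen at C3, so a late oxidation at C3 (enolate or epoxide chemistry) is needed on a molecule with three electron-rich aryl ethers and benzylic positions. The iodide of A7 is flanked by two ortho oxygens, which slows oxidative addition and CO insertion; coupling without CO would give a benzofuran and 5-exo closure an aurone. O2' must be protected in A8.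
- Comparison: this road is shorter, more convergent and better precedented in its ring-forming step. The chosen plan sets against it that O3 is carried from the benzyloxyacetyl unit and never has to be introduced by oxidation, and that ring B needs no protecting group. Whether that outweighs the uncertain rate of the cycloaddition is open.

Key step: step 11

Remark on the chemistry: diene 21 is drawn as its 1Z isomer; the configuration of this double bond is lost on aromatization and does not affect the outcome. Cycloadduct 22 and adduct 9 are racemic.

## Route

Step 1
Reactants: 1 3-hydroxy-4,5-dimethoxybenzaldehyde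
Product: 2 3,4-dimethoxy-5-(methoxymethoxy)benzaldehyde
Conditions: MOMCl, iPr2NEt, CH2Cl2, 0 °C to rt
Reagents that add atoms: chloromethyl methyl ether (MOMCl), COCCl
Why: O-alkylation of the phenol with a chloromethyl ether (MOM protection); the acetal later directs ortho-lithiation and is released by acid, and the aldehyde is untouched by the hindered amine base.

Step 2
Reactants: 2 3,4-dimethoxy-5-(methoxymethoxy)benzaldehyde
Product: 4 3,4-dimethoxy-5-(methoxymethoxy)phenol, via aryl formate 3 (not isolated)
Conditions: mCPBA, CH2Cl2, 0 °C to rt; aq NaHCO3 wash; then K2CO3 (cat.), MeOH, rt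
Reagents that add atoms: meta-chloroperbenzoic acid (mCPBA), O=C(OO)c1cccc(Cl)c1
Why: Baeyer–Villiger (Dakin-type) oxidation in which the electron-rich aryl group, with a para methoxy group, migrates in the Criegee intermediate in preference to hydride; formate 3 is then cleaved by catalytic carbonate in methanol. The MOM acetal tolerates the weak carboxylic acid and the basic methanolysis.

Step 3
Reactants: 4 3,4-dimethoxy-5-(methoxymethoxy)phenol
Product: 5 1-(benzyloxy)-3,4-dimethoxy-5-(methoxymethoxy)benzene
Conditions: BnBr, K2CO3, DMF, rt
Reagents that add atoms: benzyl bromide, BrCc1ccccc1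
Why: Williamson ether synthesis on the only free phenol; it fixes the future O5 as a benzyl ether distinct from the MOM-masked future O1.

Step 4
Reactants: 6 benzyloxyacetyl chloride
Product: 7 2-(benzyloxy)-N-methoxy-N-methylacetamide
Conditions: MeNHOMe·HCl, Et3N, CH2Cl2, 0 °C to rt
Reagents that add atoms: N,O-dimethylhydroxylamine hydrochloride, CNOC.Cl
Why: N-acylation of N,O-dimethylhydroxylamine by the acid chloride gives the Weinreb amide, an acyl donor that stops at the ketone stage with organolithiums.

Step 5
Reactants: 5 1-(benzyloxy)-3,4-dimethoxy-5-(methoxymethoxy)benzene; 7 2-(benzyloxy)-N-methoxy-N-methylacetamide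
Product: 10 2-(benzyloxy)-1-[2-(benzyloxy)-4,5-dimethoxy-6-(methoxymethoxy)phenyl]ethan-1-one, via aryllithium 8 (not isolated), via tetrahedral lithium adduct 9 (not isolated)
Conditions: n-BuLi, TMEDA, THF, −78 to −20 °C; then 7, −78 to 0 °C; aq NH4Cl
Reagents that add atoms: none
Why: Directed ortho-metalation followed by Weinreb ketone synthesis. The C–H between the MOM acetal and the benzyloxy group is flanked by two coordinating oxygens, and the chelating acetal is a stronger director than the methoxy group flanking the competing C–H. The chelated adduct 9 prevents over-addition and enolization until the quench.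

Step 6
Reactants: 10 2-(benzyloxy)-1-[2-(benzyloxy)-4,5-dimethoxy-6-(methoxymethoxy)phenyl]ethan-1-one
Product: 13 3,5-bis(benzyloxy)-7,8-dimethoxy-4H-chromen-4-one, via MOM-protected enaminone 11 (not isolated), via hydroxy enaminone 12 (not isolated)
Conditions: DMF-DMA, toluene, 110 °C; then HCl, MeOH, 50 °C
Reagents that add atoms: N,N-dimethylformamide dimethyl acetal (DMF-DMA), COC(OC)N(C)C
Why: Enaminone route to chromones. The formamide acetal condenses at the activated α-CH2 to give 11, acid removes the MOM acetal, and the freed phenol closes ring C by 6-endo-trig conjugate addition and elimination of dimethylamine. Benzyl ethers survive dilute methanolic HCl.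

Step 7
Reactants: 13 3,5-bis(benzyloxy)-7,8-dimethoxy-4H-chromen-4-one
Product: 15 3,5-bis(benzyloxy)-2-iodo-7,8-dimethoxy-4H-chromen-4-one, via 2-lithiochromone 14 (not isolated)
Conditions: LDA, THF, −78 °C; then I2, −78 °C to rt
Reagents that add atoms: iodine, II
Why: Deprotonation of a 3-substituted chromone at C2 by a hindered lithium amide at low temperature, then iodinolysis of vinyllithium 14. C2–H is the most acidic C–H (next to O1 and to the 3-alkoxy group) and C3 is blocked. LDA at −78 °C is too weak for the benzylic CH2 groups and too hindered to add at C2.

Step 8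
Reactants: 15 3,5-bis(benzyloxy)-2-iodo-7,8-dimethoxy-4H-chromen-4-one; 16 trimethylsilylacetylene
Product: 17 3,5-bis(benzyloxy)-7,8-dimethoxy-2-[(trimethylsilyl)ethynyl]-4H-chromen-4-one
Conditions: PdCl2(PPh3)2 (cat.), CuI (cat.), Et3N, THF, rt
Reagents that add atoms: none
Why: Sonogashira coupling; the 2-iodochromone is an electron-poor alkenyl iodide that adds quickly to zerovalent palladium at room temperature. A tertiary amine is used because a secondary amine would displace iodide at C2 by addition–elimination.

Step 9
Reactants: 17 3,5-bis(benzyloxy)-7,8-dimethoxy-2-[(trimethylsilyl)ethynyl]-4H-chromen-4-one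
Product: 18 3,5-bis(benzyloxy)-2-ethynyl-7,8-dimethoxy-4H-chromen-4-one
Conditions: TBAF, AcOH, THF, 0 °C
Reagents that add atoms: none
Why: Fluoride-mediated protodesilylation of the alkynylsilane; buffering with acetic acid keeps the medium non-basic, so neither fluoride nor alkoxide adds to the electrophilic enynone or opens the pyranone.

Step 10
Reactants: 19 methyl (E)-3-methoxybut-2-enoate
Product: 21 (1Z)-1,3-dimethoxy-1-(trimethylsilyloxy)buta-1,3-diene, via lithium dienolate 20 (not isolated)
Conditions: LDA, THF, −78 °C; then TMSCl, −78 °C to rt; distillation
Reagents that add atoms: chlorotrimethylsilane, C[Si](C)(C)Cl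
Why: γ-Deprotonation of the β-methoxy enoate gives the extended dienolate 20, which is silylated on oxygen to the vinylketene silyl acetal (Brassard-type diene); the geometry of the ketene acetal double bond has no consequence later.

Step 11
Reactants: 18 3,5-bis(benzyloxy)-2-ethynyl-7,8-dimethoxy-4H-chromen-4-one; 21 (1Z)-1,3-dimethoxy-1-(trimethylsilyloxy)buta-1,3-diene
Product: 24 3,5-bis(benzyloxy)-2-(2-hydroxy-4-methoxyphenyl)-7,8-dimethoxy-4H-chromen-4-one, via cyclohexa-1,4-diene cycloadduct 22 (not isolated), via aryl trimethylsilyl ether 23 (not isolated)
Conditions: 21 (excess), toluene, 110 °C, sealed tube; then 1 M HCl, THF, rt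
Reagents that add atoms: none
Why: Normal-electron-demand Diels–Alder reaction of a 1,1,3-trioxygenated butadiene with an acceptor alkyne followed by aromatization, the known route from such dienes and alkynyl ketones to resorcinol derivatives. The three donor oxygens of 21 put the largest HOMO coefficient on its CH2 terminus, and conjugation of the triple bond with the C4 carbonyl through C2=C3 puts the largest LUMO coefficient of 18 on the terminal alkyne carbon, so an asynchronous [4+2] transition state (at the limit a zwitterion that collapses to the same ring) forms C5'–C6' ahead of C1'–C2'. Ring B is closed as a six-membered carbocycle by intermolecular cycloaddition, four carbons from the diene and two from the alkyne, giving the cyclohexa-1,4-diene 22. The ketal carbon of 22 is the only stereocenter formed; it arises racemic and is erased when methanol is lost by 1,4-elimination across C2' and C5' to give the aryl silyl ether 23. Dilute acid then cleaves the O–Si bond to the free 2'-OH of 24. The step needs regioselectivity and chemoselectivity: the opposite orientation would give a 3'-hydroxy-5'-methoxy ring and is disfavoured by the matched polarization of both partners, and the other π bonds of 18 (the tetrasubstituted C2=C3 and the vinylogous ester carbonyl) are poor dienophiles. Benzyl ethers, aryl methyl ethers and the chromone are inert to heat in toluene and to brief dilute acid.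

Step 12
Reactants: 24 3,5-bis(benzyloxy)-2-(2-hydroxy-4-methoxyphenyl)-7,8-dimethoxy-4H-chromen-4-one
Product: 25 3,5-dihydroxy-2-(2-hydroxy-4-methoxyphenyl)-7,8-dimethoxy-4H-chromen-4-one
Conditions: H2 (1 atm), Pd/C, EtOAc–MeOH, rt
Reagents that add atoms: none
Why: Catalytic hydrogenolysis of the two aryl benzyl ethers under neutral conditions; the methyl ethers, the free 2'-OH and the tetrasubstituted C2=C3 bond of the flavonol are not affected at ambient pressure.

## Compound list

1 | 3-hydroxy-4,5-dimethoxybenzaldehyde | COc1cc(C=O)cc(O)c1OC | starting material
2 | 3,4-dimethoxy-5-(methoxymethoxy)benzaldehyde | COCOc1cc(C=O)cc(OC)c1OC | intermediate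
3 | 3,4-dimethoxy-5-(methoxymethoxy)phenyl formate | COCOc1cc(OC=O)cc(OC)c1OC | intermediate
4 | 3,4-dimethoxy-5-(methoxymethoxy)phenol | COCOc1cc(O)cc(OC)c1OC | intermediate
5 | 1-(benzyloxy)-3,4-dimethoxy-5-(methoxymethoxy)benzene | COCOc1cc(OCc2ccccc2)cc(OC)c1OC | intermediate
6 | benzyloxyacetyl chloride | O=C(Cl)COCc1ccccc1 | starting material
7 | 2-(benzyloxy)-N-methoxy-N-methylacetamide | CON(C)C(=O)COCc1ccccc1 | intermediate
8 | [2-(benzyloxy)-4,5-dimethoxy-6-(methoxymethoxy)phenyl]lithium | [Li]c1c(OCOC)c(OC)c(OC)cc1OCc1ccccc1 | intermediate
9 | lithium 2-(benzyloxy)-1-[2-(benzyloxy)-4,5-dimethoxy-6-(methoxymethoxy)phenyl]-1-[methoxy(methyl)amino]ethan-1-olate (racemic) | CON(C)C(O[Li])(COCc1ccccc1)c1c(OCOC)c(OC)c(OC)cc1OCc1ccccc1 | intermediate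
10 | 2-(benzyloxy)-1-[2-(benzyloxy)-4,5-dimethoxy-6-(methoxymethoxy)phenyl]ethan-1-one | O=C(COCc1ccccc1)c1c(OCOC)c(OC)c(OC)cc1OCc1ccccc1 | intermediate
11 | (Z)-2-(benzyloxy)-1-[2-(benzyloxy)-4,5-dimethoxy-6-(methoxymethoxy)phenyl]-3-(dimethylamino)prop-2-en-1-one | CN(C)/C=C(\OCc1ccccc1)C(=O)c1c(OCOC)c(OC)c(OC)cc1OCc1ccccc1 | intermediate
12 | (Z)-2-(benzyloxy)-1-[6-(benzyloxy)-2-hydroxy-3,4-dimethoxyphenyl]-3-(dimethylamino)prop-2-en-1-one | CN(C)/C=C(\OCc1ccccc1)C(=O)c1c(O)c(OC)c(OC)cc1OCc1ccccc1 | intermediate
13 | 3,5-bis(benzyloxy)-7,8-dimethoxy-4H-chromen-4-one | COc1cc(OCc2ccccc2)c2c(=O)c(OCc3ccccc3)coc2c1OC | intermediate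
14 | [3,5-bis(benzyloxy)-7,8-dimethoxy-4-oxo-4H-chromen-2-yl]lithium | [Li]c1oc2c(OC)c(OC)cc(OCc3ccccc3)c2c(=O)c1OCc1ccccc1 | intermediate
15 | 3,5-bis(benzyloxy)-2-iodo-7,8-dimethoxy-4H-chromen-4-one | COc1cc(OCc2ccccc2)c2c(=O)c(OCc3ccccc3)c(I)oc2c1OC | intermediate
16 | trimethylsilylacetylene | C#C[Si](C)(C)C | starting material
17 | 3,5-bis(benzyloxy)-7,8-dimethoxy-2-[(trimethylsilyl)ethynyl]-4H-chromen-4-one | COc1cc(OCc2ccccc2)c2c(=O)c(OCc3ccccc3)c(C#C[Si](C)(C)C)oc2c1OC | intermediate
18 | 3,5-bis(benzyloxy)-2-ethynyl-7,8-dimethoxy-4H-chromen-4-one | C#Cc1oc2c(OC)c(OC)cc(OCc3ccccc3)c2c(=O)c1OCc1ccccc1 | intermediate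
19 | methyl (E)-3-methoxybut-2-enoate | CO/C(C)=C/C(=O)OC | starting material
20 | lithium (1E)-1,3-dimethoxybuta-1,3-dien-1-olate | C=C(OC)/C=C(/OC)O[Li] | intermediate
21 | (1Z)-1,3-dimethoxy-1-(trimethylsilyloxy)buta-1,3-diene | C=C(OC)/C=C(/OC)O[Si](C)(C)C | intermediate
22 | 3,5-bis(benzyloxy)-2-[4,6-dimethoxy-6-(trimethylsilyloxy)cyclohexa-1,4-dien-1-yl]-7,8-dimethoxy-4H-chromen-4-one (racemic) | COC1=CC(OC)(O[Si](C)(C)C)C(c2oc3c(OC)c(OC)cc(OCc4ccccc4)c3c(=O)c2OCc2ccccc2)=CC1 | intermediate
23 | 3,5-bis(benzyloxy)-7,8-dimethoxy-2-[4-methoxy-2-(trimethylsilyloxy)phenyl]-4H-chromen-4-one | COc1ccc(-c2oc3c(OC)c(OC)cc(OCc4ccccc4)c3c(=O)c2OCc2ccccc2)c(O[Si](C)(C)C)c1 | intermediate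
24 | 3,5-bis(benzyloxy)-2-(2-hydroxy-4-methoxyphenyl)-7,8-dimethoxy-4H-chromen-4-one | COc1ccc(-c2oc3c(OC)c(OC)cc(OCc4ccccc4)c3c(=O)c2OCc2ccccc2)c(O)c1 | intermediate
25 | 3,5-dihydroxy-2-(2-hydroxy-4-methoxyphenyl)-7,8-dimethoxy-4H-chromen-4-one (3,5,2'-trihydroxy-7,8,4'-trimethoxyflavone) | COc1ccc(-c2oc3c(OC)c(OC)cc(O)c3c(=O)c2O)c(O)c1 | target

## Step count and risks

Total step count: 12. Longest linear sequence: 10 steps (steps 1, 2, 3, 5, 6, 7, 8, 9, 11 and 12, from aldehyde 1); steps 4 and 10 prepare the side components 7 and 21.

**Step 11 (key step).**
- What may go wrong: the cycloaddition may be too slow to compete with thermal decomposition or hydrolysis of the diene. The alkyne is activated only through C2=C3, and the 3-benzyloxy group feeds electron density back toward C2. A Michael-type addition that stops at an open-chain adduct, or loss of the silyloxy group instead of methanol on aromatization (which would leave a 2'-methyl ether), are the other failure processes.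
- Fallback: ring B would be attached as a whole by Suzuki–Miyaura coupling, setting out from iodide 15. 2-Bromo-5-methoxyphenol would be benzylated (BnBr, K2CO3) to 2-(benzyloxy)-1-bromo-4-methoxybenzene F1. Miyaura borylation (bis(pinacolato)diboron, PdCl2(dppf), KOAc) would give 2-[2-(benzyloxy)-4-methoxyphenyl]-4,4,5,5-tetramethyl-1,3,2-dioxaborolane F2. Coupling of F2 with 15 (Pd(PPh3)4, K2CO3, dioxane–water) would give 3,5-bis(benzyloxy)-2-[2-(benzyloxy)-4-methoxyphenyl]-7,8-dimethoxy-4H-chromen-4-one F3. Hydrogenolysis of all three benzyl ethers comes back to the route at 25.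

**Step 5.**
- What may go wrong: lithiation may leak to the C–H between the benzyloxy and methoxy groups, because the preference rests only on the MOM acetal outranking a methoxy group. Deprotonation of a benzylic OCH2 followed by Wittig rearrangement is also possible, as is slow acyl transfer to the doubly ortho-substituted aryllithium.
- Fallback: the carbon would be introduced by a formylation that can occur at only one position, setting out from 5. Acid (HCl, MeOH) would remove the MOM group to give 5-(benzyloxy)-2,3-dimethoxyphenol F4. Ortho-specific formylation (MgCl2, Et3N, paraformaldehyde, MeCN, reflux) can reach only the single free ortho position and would give 6-(benzyloxy)-2-hydroxy-3,4-dimethoxybenzaldehyde F5. MOM protection would give 6-(benzyloxy)-3,4-dimethoxy-2-(methoxymethoxy)benzaldehyde F6. Addition of (benzyloxymethyl)lithium, generated from tributyl[(benzyloxy)methyl]stannane and n-BuLi, would give racemic 2-(benzyloxy)-1-[2-(benzyloxy)-4,5-dimethoxy-6-(methoxymethoxy)phenyl]ethan-1-ol F7. Dess–Martin oxidation comes back to the route at ketone 10.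

**Step 7.**
- What may go wrong: the amide base may add at C2 and open the pyranone, or metalation may be incomplete, so that iodination returns starting chromone or ring-opened material.
- Fallback: the C2 substituent would be built during ring closure, setting out from ketone 10. Claisen condensation with dimethyl oxalate (NaOMe) would give methyl 3-(benzyloxy)-4-[2-(benzyloxy)-4,5-dimethoxy-6-(methoxymethoxy)phenyl]-2,4-dioxobutanoate F8 (racemic, enolizable). Methanolic HCl would convert it by MOM cleavage and cyclodehydration into methyl 3,5-bis(benzyloxy)-7,8-dimethoxy-4-oxo-4H-chromene-2-carboxylate F9. NaBH4 would reduce the activated ester to 3,5-bis(benzyloxy)-2-(hydroxymethyl)-7,8-dimethoxy-4H-chromen-4-one F10, and MnO2 would give 3,5-bis(benzyloxy)-7,8-dimethoxy-4-oxo-4H-chromene-2-carbaldehyde F11. Seyferth–Gilbert homologation with the Ohira–Bestmann reagent (K2CO3, MeOH, 0 °C) comes back to the route at alkyne 18, bypassing steps 6 to 9.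

**Step 9.**
- What may go wrong: fluoride or adventitious hydroxide may add to the enynone in conjugate fashion, or the terminal alkyne may oligomerize during unmasking, since the same polarization that serves the key step makes 18 an acceptor.
- Fallback: the ethynyl group would be introduced without a silyl mask, setting out from iodide 15. Stille coupling with tributyl(ethynyl)stannane (Pd(PPh3)4, toluene, 80 °C) comes back to the route at 18 directly, with no fluoride or base and no new compound.

## Further compounds

F1 | step 11 | 2-(benzyloxy)-1-bromo-4-methoxybenzene | COc1ccc(Br)c(OCc2ccccc2)c1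
F2 | step 11 | 2-[2-(benzyloxy)-4-methoxyphenyl]-4,4,5,5-tetramethyl-1,3,2-dioxaborolane | COc1ccc(B2OC(C)(C)C(C)(C)O2)c(OCc2ccccc2)c1
F3 | step 11 | 3,5-bis(benzyloxy)-2-[2-(benzyloxy)-4-methoxyphenyl]-7,8-dimethoxy-4H-chromen-4-one | COc1ccc(-c2oc3c(OC)c(OC)cc(OCc4ccccc4)c3c(=O)c2OCc2ccccc2)c(OCc2ccccc2)c1
F4 | step 5 | 5-(benzyloxy)-2,3-dimethoxyphenol | COc1cc(OCc2ccccc2)cc(O)c1OC
F5 | step 5 | 6-(benzyloxy)-2-hydroxy-3,4-dimethoxybenzaldehyde | COc1cc(OCc2ccccc2)c(C=O)c(O)c1OC
F6 | step 5 | 6-(benzyloxy)-3,4-dimethoxy-2-(methoxymethoxy)benzaldehyde | COCOc1c(C=O)c(OCc2ccccc2)cc(OC)c1OC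
F7 | step 5 | 2-(benzyloxy)-1-[2-(benzyloxy)-4,5-dimethoxy-6-(methoxymethoxy)phenyl]ethan-1-ol (racemic) | COCOc1c(C(O)COCc2ccccc2)c(OCc2ccccc2)cc(OC)c1OC
F8 | step 7 | methyl 3-(benzyloxy)-4-[2-(benzyloxy)-4,5-dimethoxy-6-(methoxymethoxy)phenyl]-2,4-dioxobutanoate (racemic) | COC(=O)C(=O)C(OCc1ccccc1)C(=O)c1c(OCOC)c(OC)c(OC)cc1OCc1ccccc1
F9 | step 7 | methyl 3,5-bis(benzyloxy)-7,8-dimethoxy-4-oxo-4H-chromene-2-carboxylate | COC(=O)c1oc2c(OC)c(OC)cc(OCc3ccccc3)c2c(=O)c1OCc1ccccc1
F10 | step 7 | 3,5-bis(benzyloxy)-2-(hydroxymethyl)-7,8-dimethoxy-4H-chromen-4-one | OCc1oc2c(OC)c(OC)cc(OCc3ccccc3)c2c(=O)c1OCc1ccccc1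
F11 | step 7 | 3,5-bis(benzyloxy)-7,8-dimethoxy-4-oxo-4H-chromene-2-carbaldehyde | O=Cc1oc2c(OC)c(OC)cc(OCc3ccccc3)c2c(=O)c1OCc1ccccc1
F0 | step 9 | none | none
A1 | alternative 1 | 5-(benzyloxy)-7,8-dimethoxy-4'-methoxyflavonol with O3 and O2' joined by a CH2 bridge (seven-membered 1,3-dioxepine between rings C and B) | COc1ccc2c(c1)OCOc1c-2oc2c(OC)c(OC)cc(OCc3ccccc3)c2c1=O
A2 | alternative 1 | 5-(benzyloxy)-3-[(2-bromo-5-methoxyphenoxy)methoxy]-7,8-dimethoxy-4H-chromen-4-one | COc1ccc(Br)c(OCOc2coc3c(OC)c(OC)cc(OCc4ccccc4)c3c2=O)c1
A3 | alternative 2 | 3-(benzyloxy)-2-[2-(benzyloxy)-4-methoxyphenyl]-7,8-dimethoxy-4-oxo-4H-chromen-5-yl trifluoromethanesulfonate | COc1ccc(-c2oc3c(OC)c(OC)cc(OS(=O)(=O)C(F)(F)F)c3c(=O)c2OCc2ccccc2)c(OCc2ccccc2)c1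
A4 | alternative 2 | 4,5-dimethoxy-3-(trimethylsilyl)-1,2-phenylene bis(trifluoromethanesulfonate) | COc1cc(OS(=O)(=O)C(F)(F)F)c(OS(=O)(=O)C(F)(F)F)c([Si](C)(C)C)c1OC
A5 | alternative 2 | methyl 2-(benzyloxy)-3-[2-(benzyloxy)-4-methoxyphenyl]-3-oxopropanoate (racemic) | COC(=O)C(OCc1ccccc1)C(=O)c1ccc(OC)cc1OCc1ccccc1
A6 | alternative 3 | 5-(benzyloxy)-2-[2-(benzyloxy)-4-methoxyphenyl]-7,8-dimethoxy-4H-chromen-4-one | COc1ccc(-c2cc(=O)c3c(OCc4ccccc4)cc(OC)c(OC)c3o2)c(OCc2ccccc2)c1
A7 | alternative 3 | 3-(benzyloxy)-2-iodo-5,6-dimethoxyphenol | COc1cc(OCc2ccccc2)c(I)c(O)c1OC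
A8 | alternative 3 | 2-(benzyloxy)-1-ethynyl-4-methoxybenzene | C#Cc1ccc(OC)cc1OCc1ccccc1
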